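**Plan**

- Feature: deleting O1 from the C10–O1–C15 link of the 2,8-dioxabicyclo[3.2.1]octane leaves a 7-oxabicyclo[2.2.1]heptan-2-one in which the tertiary, O2-bearing bridgehead C10 is bonded directly to the carbonyl carbon C15; oxygen insertion into that bond makes the ketal.
- Retrosynthetic cuts, in order: aryl O–Me and both acetates; C1′–O (epoxide opening); C8–C9 (alkenyl triflate + aldehyde); C15–C16 (alkenylalane + lactol acetate); O1 (Baeyer–Villiger); O2–C13 (transannular etherification); C10–C11 and C14–C15 (Diels–Alder).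
- Forward: carbocycle by Diels–Alder, epoxide and trans-diol, oxygen bridge O2 (7-oxanorbornane), ring expansion to the dioxabicyclooctanone, C15 side chain, C8/C7/aryl unit, C9 epoxide, acetates, hydroquinone.
- Stereochemistry: C10 from a Sharpless epoxidation (D-tartrate) matched to a CBS-derived carbinol; C13 forced by the bridge; C15 by exo attack on the bicyclic oxocarbenium ion; C8 by CBS reduction; C9 by hydroxyl-directed epoxidation; C16=C17 geometry by syn-carboalumination.

Key step: step 9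

Numbering used throughout (target numbering): ArCH2 = C7, CHOAc = C8, C(OH) = C9, its CH2OAc = C1′, ketal carbon = C10, ring CH2CH2 = C11–C12, methyl-bearing bridgehead = C13, ring CH2 = C14, ring OCH = C15, alkene = C16=C17; O1 joins C10 and C15, O2 joins C10 and C13.

"Bic" stands for the unit (1R,3S,5R)-3-[(1E)-2,6-dimethylhepta-1,5-dien-1-yl]-5-methyl-2,8-dioxabicyclo[3.2.1]octan-1-yl.

Remark on the chemistry: acetate 14 (C15 epimers), enol ether 24 (E/Z) and alcohol 26 (C8 epimers) are carried as mixtures because that element is re-set or lost in the next operation; their SMILES leave it undefined. All five starting materials are assumed to be commercially available.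

**Route**

Step 1
Reactants: 1 isoprene; 2 but-3-yn-2-one
Product: 3 1-(4-methylcyclohexa-1,4-dien-1-yl)ethan-1-one
Conditions: AlCl3 (0.2 equiv), CH2Cl2, 0 °C, argon
Reagents that add atoms: none
Why: Lewis-acid-promoted Diels–Alder reaction of a 2-substituted diene with an ynone should give mainly the 1,4-disubstituted ("para") cyclohexa-1,4-diene, with no stereocentre formed; the diene is used at once to avoid aromatisation.

Step 2
Reactants: 3 1-(4-methylcyclohexa-1,4-dien-1-yl)ethan-1-one
Product: 4 (1R)-1-(4-methylcyclohexa-1,4-dien-1-yl)ethan-1-ol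
Conditions: (S)-2-methyl-CBS-oxazaborolidine (0.2 equiv), catecholborane, toluene, −78 °C
Reagents that add atoms: none
Why: Corey–Bakshi–Shibata reduction with the dienyl group as the large and methyl as the small substituent should give the (R)-carbinol, and catecholborane should leave the isolated alkene alone.

Step 3
Reactants: 4 (1R)-1-(4-methylcyclohexa-1,4-dien-1-yl)ethan-1-ol
Product: 5 (1R)-1-[(1R,6R)-4-methyl-7-oxabicyclo[4.1.0]hept-3-en-1-yl]ethan-1-ol
Conditions: Ti(OiPr)4 (0.1 equiv), D-(−)-diisopropyl tartrate (0.12 equiv), t-BuOOH, 4 Å molecular sieves, CH2Cl2, −20 °C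
Reagents that add atoms: tert-butyl hydroperoxide, CC(C)(C)OO
Why: Sharpless asymmetric epoxidation in its matched kinetic-resolution mode: the D-tartrate catalyst epoxidises only the allylic alkene of the (R)-alcohol, from the face that makes C10 R (erythro epoxy alcohol), so reagent and carbinol reinforce each other and any (S)-alcohol is left behind.

Step 4
Reactants: 5 (1R)-1-[(1R,6R)-4-methyl-7-oxabicyclo[4.1.0]hept-3-en-1-yl]ethan-1-ol
Product: 6 (1S,6R)-6-hydroxy-6-[(1R)-1-hydroxyethyl]-3-methylcyclohex-3-en-1-yl benzoate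
Conditions: Ti(OiPr)4 (1.5 equiv), PhCO2H, CH2Cl2, rt
Reagents that add atoms: benzoic acid, OC(=O)c1ccccc1
Why: Ti(OiPr)4-mediated opening of a 2,3-epoxy alcohol by a carboxylic acid at C3 (here C15) with inversion; the titanium chelate steers benzoate away from the tertiary C10, whose C–O bond and configuration are kept.

Step 5
Reactants: 6 (1S,6R)-6-hydroxy-6-[(1R)-1-hydroxyethyl]-3-methylcyclohex-3-en-1-yl benzoate
Product: 7 (1S,6S)-6-[(1R)-1-{[tert-butyl(dimethyl)silyl]oxy}ethyl]-6-hydroxy-3-methylcyclohex-3-en-1-yl benzoate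
Conditions: TBSOTf (1.1 equiv), 2,6-lutidine, CH2Cl2, −78 °C
Reagents that add atoms: tert-butyldimethylsilyl trifluoromethanesulfonate, CC(C)(C)[Si](C)(C)OS(=O)(=O)C(F)(F)F
Why: silylation with a silyl triflate at low temperature should take the secondary hydroxyl and leave the tertiary C10 hydroxyl free.

Step 6
Reactants: 7 (1S,6S)-6-[(1R)-1-{[tert-butyl(dimethyl)silyl]oxy}ethyl]-6-hydroxy-3-methylcyclohex-3-en-1-yl benzoate
Product: 8 (1S,2S)-1-[(1R)-1-{[tert-butyl(dimethyl)silyl]oxy}ethyl]-4-methylcyclohex-4-ene-1,2-diol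
Conditions: K2CO3, MeOH, rt
Reagents that add atoms: none
Why: base-catalysed transesterification removes the benzoate, which could otherwise take part as a neighbouring group in the next step, and leaves the silyl ether intact.

Step 7
Reactants: 8 (1S,2S)-1-[(1R)-1-{[tert-butyl(dimethyl)silyl]oxy}ethyl]-4-methylcyclohex-4-ene-1,2-diol
Product: 10 (1S,2S,4R)-1-[(1R)-1-{[tert-butyl(dimethyl)silyl]oxy}ethyl]-4-methyl-7-oxabicyclo[2.2.1]heptan-2-ol, via organomercurial 9 (not isolated)
Conditions: Hg(OCOCF3)2, NaHCO3, CH2Cl2, 0 °C; then NaBH4, 3 M aq. NaOH, 0 °C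
Reagents that add atoms: none
Why: intramolecular alkoxymercuration–demercuration of a cyclohex-3-enol (the cineole-type closure): the tertiary C10 hydroxyl adds across the ring in the Markovnikov sense to the methyl-bearing C13, which must take the configuration cis to C10–O, and borohydride then replaces mercury at C12 by hydrogen.

Step 8
Reactants: 10 (1S,2S,4R)-1-[(1R)-1-{[tert-butyl(dimethyl)silyl]oxy}ethyl]-4-methyl-7-oxabicyclo[2.2.1]heptan-2-ol
Product: 11 (1R,4R)-1-[(1R)-1-{[tert-butyl(dimethyl)silyl]oxy}ethyl]-4-methyl-7-oxabicyclo[2.2.1]heptan-2-one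
Conditions: Dess–Martin periodinane, NaHCO3, CH2Cl2, 0 °C to rt
Reagents that add atoms: none
Why: Dess–Martin oxidation of the secondary alcohol under buffered, non-basic conditions should avoid β-elimination of the oxygen bridge.

Step 9
Reactants: 11 (1R,4R)-1-[(1R)-1-{[tert-butyl(dimethyl)silyl]oxy}ethyl]-4-methyl-7-oxabicyclo[2.2.1]heptan-2-one
Product: 12 (1S,5R)-1-[(1R)-1-{[tert-butyl(dimethyl)silyl]oxy}ethyl]-5-methyl-2,8-dioxabicyclo[3.2.1]octan-3-one
Conditions: mCPBA (2 equiv), NaHCO3, CH2Cl2, 0 °C to rt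
Reagents that add atoms: 3-chloroperbenzoic acid, OOC(=O)c1cccc(Cl)c1
Why: Baeyer–Villiger oxidation: the peracid adds to the strained C15 ketone to give the Criegee adduct, and the bridgehead C10 shifts from C15 to oxygen as 3-chlorobenzoate leaves, forming C10–O1 and O1–C15. The closest known reaction is the Baeyer–Villiger oxidation of 7-oxabicyclo[2.2.1]heptan-2-ones, which goes by migration of the oxygen-bearing bridgehead. No ring is closed by cyclisation: the six-membered 1,3-dioxan-4-one ring (C10–O1–C15–C14–C13–O2) arises by one-atom expansion of the five-membered carbocycle through a concerted 1,2-shift. No new stereocentre is formed; C10 migrates with retention and C13 is untouched, so both keep the configurations set in steps 3 and 7 (the descriptor of C10 changes only through the priority rules). The selectivity needed is migration of C10 and not of the C14 methylene, and it is secured because C10 is tertiary and a lone pair on the bridging O2 stabilises the electron-deficient migrating carbon. The silyl ether, the only other functional group, is inert to buffered peracid.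

Step 10
Reactants: 12 (1S,5R)-1-[(1R)-1-{[tert-butyl(dimethyl)silyl]oxy}ethyl]-5-methyl-2,8-dioxabicyclo[3.2.1]octan-3-one
Product: 14 (1S,5R)-1-[(1R)-1-{[tert-butyl(dimethyl)silyl]oxy}ethyl]-5-methyl-2,8-dioxabicyclo[3.2.1]octan-3-yl acetate (both C3 epimers), via aluminium hemiacetal 13 (not isolated)
Conditions: i-Bu2AlH, CH2Cl2, −78 °C; then pyridine, DMAP, Ac2O, −78 to −20 °C
Reagents that add atoms: acetic anhydride, CC(=O)OC(C)=O
Why: reductive acetylation of a lactone (hydride addition to the aluminium hemiacetal, acetylated in the cold before it can open) gives the α-acetoxy ether; the new acetal centre needs no control.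

Step 11
Reactants: 15 5-bromo-2-methylpent-2-ene; 16 lithium acetylide–ethylenediamine complex (LiC≡CH·H2NCH2CH2NH2)
Product: 17 6-methylhept-5-en-1-yne
Conditions: DMSO, 10 °C to rt
Reagents that add atoms: none
Why: SN2 alkylation of lithium acetylide by a primary bromide in a dipolar aprotic solvent.

Step 12
Reactants: 17 6-methylhept-5-en-1-yne; 14 (1S,5R)-1-[(1R)-1-{[tert-butyl(dimethyl)silyl]oxy}ethyl]-5-methyl-2,8-dioxabicyclo[3.2.1]octan-3-yl acetate
Product: 19 tert-butyl[(1R)-1-Bic-ethoxy]dimethylsilane, via alkenylalane 18 (not isolated)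
Conditions: 17, AlMe3, Cp2ZrCl2 (0.2 equiv), CH2Cl2, 0 °C to rt; excess AlMe3 removed in vacuo; then 14, CH2Cl2, −78 to 0 °C
Reagents that add atoms: trimethylaluminium, C[Al](C)C
Why: Negishi zirconium-catalysed syn-carboalumination sets the (E)-2-methylalkenyl geometry; the alane then ionises the anomeric acetate and transfers its alkenyl group to the C15 oxocarbenium ion from the exo face (anti to the C11–C12 bridge), which places the side chain equatorial, that is (15S). Excess AlMe3 is removed first so that methyl transfer does not compete.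

Step 13
Reactants: 19 tert-butyl[(1R)-1-Bic-ethoxy]dimethylsilane
Product: 20 (1R)-1-Bic-ethan-1-ol
Conditions: Bu4NF, THF, rt
Reagents that add atoms: none
Why: fluoride-induced desilylation; the ketal, the allylic ether and the alkenes are inert to fluoride.

Step 14
Reactants: 20 (1R)-1-Bic-ethan-1-ol
Product: 21 1-Bic-ethan-1-one
Conditions: Dess–Martin periodinane, NaHCO3, CH2Cl2, rt
Reagents that add atoms: none
Why: Dess–Martin oxidation of the secondary carbinol to the methyl ketone under buffered conditions that spare the ketal and the alkenes; the auxiliary C9 carbinol centre is removed here as planned.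

Step 15
Reactants: 21 1-Bic-ethan-1-one
Product: 22 1-Bic-ethenyl trifluoromethanesulfonate
Conditions: KN(SiMe3)2, THF, −78 °C; then PhNTf2, −78 to 0 °C
Reagents that add atoms: N-phenylbis(trifluoromethanesulfonimide), O=S(=O)(N(c1ccccc1)S(=O)(=O)C(F)(F)F)C(F)(F)F
Why: enolate O-triflation; only the methyl group can enolise because C10 is quaternary, so a single enol triflate with the C9=C1′ methylene should result.

Step 16
Reactants: 23 2,5-dimethoxy-4-methylbenzaldehyde
Product: 25 2-(2,5-dimethoxy-4-methylphenyl)acetaldehyde, via enol ether 24 (not isolated)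
Conditions: Ph3P(CH2OMe)Cl, KOt-Bu, THF, 0 °C; then 2 M aq. HCl, THF, rt
Reagents that add atoms: (methoxymethyl)triphenylphosphonium chloride, COC[P+](c1ccccc1)(c1ccccc1)c1ccccc1.[Cl-]; water, O
Why: Wittig methoxymethylenation followed by hydrolysis of the enol ether is the standard one-carbon homologation of an aryl aldehyde; the aldehyde is used at once.

Step 17
Reactants: 22 1-Bic-ethenyl trifluoromethanesulfonate; 25 2-(2,5-dimethoxy-4-methylphenyl)acetaldehyde
Product: 26 3-Bic-1-(2,5-dimethoxy-4-methylphenyl)but-3-en-2-ol (both C2 epimers)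
Conditions: CrCl2 (4 equiv), NiCl2 (2 mol%), DMF, rt
Reagents that add atoms: none
Why: Nozaki–Hiyama–Kishi coupling of an alkenyl triflate with an aldehyde forms C8–C9 under non-basic conditions that tolerate the enolisable arylacetaldehyde; no control at C8 is sought because the centre is re-set in step 19.

Step 18
Reactants: 26 3-Bic-1-(2,5-dimethoxy-4-methylphenyl)but-3-en-2-ol
Product: 27 3-Bic-1-(2,5-dimethoxy-4-methylphenyl)but-3-en-2-one
Conditions: Dess–Martin periodinane, NaHCO3, CH2Cl2, 0 °C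
Reagents that add atoms: none
Why: Dess–Martin oxidation of the allylic alcohol merges both C8 epimers into one enone.

Step 19
Reactants: 27 3-Bic-1-(2,5-dimethoxy-4-methylphenyl)but-3-en-2-one
Product: 28 (2R)-3-Bic-1-(2,5-dimethoxy-4-methylphenyl)but-3-en-2-ol
Conditions: (S)-2-methyl-CBS-oxazaborolidine (0.3 equiv), catecholborane, toluene, −78 °C
Reagents that add atoms: none
Why: Corey–Bakshi–Shibata reduction in which the alkenyl group carrying the quaternary ketal carbon is the large and the arylmethyl group the small substituent should give the (8R)-carbinol under reagent control.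

Step 20
Reactants: 28 (2R)-3-Bic-1-(2,5-dimethoxy-4-methylphenyl)but-3-en-2-ol
Product: 29 (1R)-1-[(2S)-2-Bic-oxiran-2-yl]-2-(2,5-dimethoxy-4-methylphenyl)ethan-1-ol
Conditions: VO(acac)2 (5 mol%), t-BuOOH, CH2Cl2, 0 °C
Reagents that add atoms: tert-butyl hydroperoxide, CC(C)(C)OO
Why: hydroxyl-directed epoxidation of a 2-substituted allylic alcohol: A(1,2) strain against the bulky C10 substituent puts the carbinol hydrogen in the plane and the arylmethyl group on the far face, so oxygen is delivered erythro and C9 becomes S; the two isolated trisubstituted alkenes are not touched.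

Step 21
Reactants: 29 (1R)-1-[(2S)-2-Bic-oxiran-2-yl]-2-(2,5-dimethoxy-4-methylphenyl)ethan-1-ol
Product: 30 (2S,3R)-2-Bic-4-(2,5-dimethoxy-4-methylphenyl)-2,3-dihydroxybutyl acetate
Conditions: Ti(OiPr)4 (1.5 equiv), AcOH, CH2Cl2, rt
Reagents that add atoms: acetic acid, CC(O)=O
Why: Ti(OiPr)4-mediated opening of the 2,3-epoxy alcohol by a carboxylic acid at the primary C3 (C1′) leaves the C9–O bond and its configuration untouched; any acetyl shift to the C8 hydroxyl is levelled in step 22.

Step 22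
Reactants: 30 (2S,3R)-2-Bic-4-(2,5-dimethoxy-4-methylphenyl)-2,3-dihydroxybutyl acetate
Product: 31 (2S,3R)-3-acetoxy-2-Bic-4-(2,5-dimethoxy-4-methylphenyl)-2-hydroxybutyl acetate
Conditions: Ac2O, pyridine, DMAP (cat.), CH2Cl2, 0 °C to rt
Reagents that add atoms: acetic anhydride, CC(=O)OC(C)=O
Why: acylation of the secondary C8 hydroxyl; the tertiary C9 hydroxyl should not react under these conditions.

Step 23
Reactants: 31 (2S,3R)-3-acetoxy-2-Bic-4-(2,5-dimethoxy-4-methylphenyl)-2-hydroxybutyl acetate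
Product: 33 (2S,3R)-3-acetoxy-2-Bic-4-(2,5-dihydroxy-4-methylphenyl)-2-hydroxybutyl acetate, via quinone 32 (not isolated)
Conditions: (NH4)2Ce(NO3)6, MeCN–H2O, 0 °C, short contact; then aq. Na2S2O4, EtOAc
Reagents that add atoms: water, O
Why: oxidative demethylation of the hydroquinone dimethyl ether by tetravalent cerium gives the quinone, which dithionite reduces to the hydroquinone; the arene is the most easily oxidised group, so the alkenes, acetates and ketal should survive the brief cold treatment.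

**Compound list**

1 | isoprene (2-methylbuta-1,3-diene) | CC(=C)C=C | starting material
2 | but-3-yn-2-one | CC(=O)C#C | starting material
3 | 1-(4-methylcyclohexa-1,4-dien-1-yl)ethan-1-one | CC(=O)C1=CCC(C)=CC1 | intermediate
4 | (1R)-1-(4-methylcyclohexa-1,4-dien-1-yl)ethan-1-ol | C[C@@H](O)C1=CCC(C)=CC1 | intermediate
5 | (1R)-1-[(1R,6R)-4-methyl-7-oxabicyclo[4.1.0]hept-3-en-1-yl]ethan-1-ol | C[C@@H](O)[C@]12CC=C(C)C[C@H]1O2 | intermediate
6 | (1S,6R)-6-hydroxy-6-[(1R)-1-hydroxyethyl]-3-methylcyclohex-3-en-1-yl benzoate | C[C@@H](O)[C@]1(O)CC=C(C)C[C@@H]1OC(=O)c1ccccc1 | intermediate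
7 | (1S,6S)-6-[(1R)-1-{[tert-butyl(dimethyl)silyl]oxy}ethyl]-6-hydroxy-3-methylcyclohex-3-en-1-yl benzoate | C[C@@H](O[Si](C)(C)C(C)(C)C)[C@]1(O)CC=C(C)C[C@@H]1OC(=O)c1ccccc1 | intermediate
8 | (1S,2S)-1-[(1R)-1-{[tert-butyl(dimethyl)silyl]oxy}ethyl]-4-methylcyclohex-4-ene-1,2-diol | C[C@@H](O[Si](C)(C)C(C)(C)C)[C@]1(O)CC=C(C)C[C@@H]1O | intermediate
9 | {(1S,2S,4S,5S)-4-[(1R)-1-{[tert-butyl(dimethyl)silyl]oxy}ethyl]-5-hydroxy-1-methyl-7-oxabicyclo[2.2.1]heptan-2-yl}mercury trifluoroacetate (mercury endo, at C12) | C[C@@H](O[Si](C)(C)C(C)(C)C)[C@]12C[C@H]([Hg]OC(=O)C(F)(F)F)[C@](C)(C[C@@H]1O)O2 | intermediate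
10 | (1S,2S,4R)-1-[(1R)-1-{[tert-butyl(dimethyl)silyl]oxy}ethyl]-4-methyl-7-oxabicyclo[2.2.1]heptan-2-ol (hydroxyl endo) | C[C@@H](O[Si](C)(C)C(C)(C)C)[C@]12CC[C@](C)(C[C@@H]1O)O2 | intermediate
11 | (1R,4R)-1-[(1R)-1-{[tert-butyl(dimethyl)silyl]oxy}ethyl]-4-methyl-7-oxabicyclo[2.2.1]heptan-2-one | C[C@@H](O[Si](C)(C)C(C)(C)C)[C@]12CC[C@](C)(CC1=O)O2 | intermediate
12 | (1S,5R)-1-[(1R)-1-{[tert-butyl(dimethyl)silyl]oxy}ethyl]-5-methyl-2,8-dioxabicyclo[3.2.1]octan-3-one | C[C@@H](O[Si](C)(C)C(C)(C)C)[C@]12CC[C@](C)(CC(=O)O1)O2 | intermediate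
13 | {[(1S,5R)-1-[(1R)-1-{[tert-butyl(dimethyl)silyl]oxy}ethyl]-5-methyl-2,8-dioxabicyclo[3.2.1]octan-3-yl]oxy}bis(2-methylpropyl)alane (C3 epimers) | C[C@@H](O[Si](C)(C)C(C)(C)C)[C@]12CC[C@](C)(CC(O[Al](CC(C)C)CC(C)C)O1)O2 | intermediate
14 | (1S,5R)-1-[(1R)-1-{[tert-butyl(dimethyl)silyl]oxy}ethyl]-5-methyl-2,8-dioxabicyclo[3.2.1]octan-3-yl acetate (C3 epimers) | C[C@@H](O[Si](C)(C)C(C)(C)C)[C@]12CC[C@](C)(CC(OC(C)=O)O1)O2 | intermediate
15 | 5-bromo-2-methylpent-2-ene | CC(C)=CCCBr | starting material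
16 | lithium acetylide–ethylenediamine complex | [Li]C#C.NCCN | starting material
17 | 6-methylhept-5-en-1-yne | CC(C)=CCCC#C | intermediate
18 | [(1E)-2,6-dimethylhepta-1,5-dien-1-yl]dimethylalane | CC(C)=CCC/C(C)=C/[Al](C)C | intermediate
19 | tert-butyl[(1R)-1-Bic-ethoxy]dimethylsilane | C[C@@H](O[Si](C)(C)C(C)(C)C)[C@]12CC[C@](C)(C[C@@H](/C=C(\C)CCC=C(C)C)O1)O2 | intermediate
20 | (1R)-1-Bic-ethan-1-ol | C[C@@H](O)[C@]12CC[C@](C)(C[C@@H](/C=C(\C)CCC=C(C)C)O1)O2 | intermediate
21 | 1-Bic-ethan-1-one | CC(=O)[C@]12CC[C@](C)(C[C@@H](/C=C(\C)CCC=C(C)C)O1)O2 | intermediate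
22 | 1-Bic-ethenyl trifluoromethanesulfonate | C=C(OS(=O)(=O)C(F)(F)F)[C@]12CC[C@](C)(C[C@@H](/C=C(\C)CCC=C(C)C)O1)O2 | intermediate
23 | 2,5-dimethoxy-4-methylbenzaldehyde | COc1cc(C)c(OC)cc1C=O | starting material
24 | 1,4-dimethoxy-2-(2-methoxyethenyl)-5-methylbenzene (E/Z mixture) | COC=Cc1cc(OC)c(C)cc1OC | intermediate
25 | 2-(2,5-dimethoxy-4-methylphenyl)acetaldehyde | COc1cc(C)c(OC)cc1CC=O | intermediate
26 | 3-Bic-1-(2,5-dimethoxy-4-methylphenyl)but-3-en-2-ol (C2 epimers) | C=C(C(O)Cc1cc(OC)c(C)cc1OC)[C@]12CC[C@](C)(C[C@@H](/C=C(\C)CCC=C(C)C)O1)O2 | intermediate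
27 | 3-Bic-1-(2,5-dimethoxy-4-methylphenyl)but-3-en-2-one | C=C(C(=O)Cc1cc(OC)c(C)cc1OC)[C@]12CC[C@](C)(C[C@@H](/C=C(\C)CCC=C(C)C)O1)O2 | intermediate
28 | (2R)-3-Bic-1-(2,5-dimethoxy-4-methylphenyl)but-3-en-2-ol | C=C([C@H](O)Cc1cc(OC)c(C)cc1OC)[C@]12CC[C@](C)(C[C@@H](/C=C(\C)CCC=C(C)C)O1)O2 | intermediate
29 | (1R)-1-[(2S)-2-Bic-oxiran-2-yl]-2-(2,5-dimethoxy-4-methylphenyl)ethan-1-ol | O[C@H](Cc1cc(OC)c(C)cc1OC)[C@@]1(CO1)[C@]23CC[C@](C)(C[C@@H](/C=C(\C)CCC=C(C)C)O2)O3 | intermediate
30 | (2S,3R)-2-Bic-4-(2,5-dimethoxy-4-methylphenyl)-2,3-dihydroxybutyl acetate | CC(=O)OC[C@](O)([C@H](O)Cc1cc(OC)c(C)cc1OC)[C@]12CC[C@](C)(C[C@@H](/C=C(\C)CCC=C(C)C)O1)O2 | intermediate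
31 | (2S,3R)-3-acetoxy-2-Bic-4-(2,5-dimethoxy-4-methylphenyl)-2-hydroxybutyl acetate | CC(=O)OC[C@](O)([C@@H](Cc1cc(OC)c(C)cc1OC)OC(C)=O)[C@]12CC[C@](C)(C[C@@H](/C=C(\C)CCC=C(C)C)O1)O2 | intermediate
32 | (2S,3R)-3-acetoxy-2-Bic-2-hydroxy-4-(4-methyl-3,6-dioxocyclohexa-1,4-dien-1-yl)butyl acetate | CC(=O)OC[C@](O)([C@@H](CC1=CC(=O)C(C)=CC1=O)OC(C)=O)[C@]12CC[C@](C)(C[C@@H](/C=C(\C)CCC=C(C)C)O1)O2 | intermediate
33 | (2S,3R)-3-acetoxy-2-Bic-4-(2,5-dihydroxy-4-methylphenyl)-2-hydroxybutyl acetate | CC(=O)OC[C@](O)([C@@H](Cc1cc(O)c(C)cc1O)OC(C)=O)[C@]12CC[C@](C)(C[C@@H](/C=C(\C)CCC=C(C)C)O1)O2 | target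

**Count**

Total step count: 23. Longest linear sequence: 21 steps (steps 1–10, 12–15, 17–23).

**Steps most likely to fail**

Step 4. Benzoate may be delivered to the tertiary epoxide carbon C10, or isopropoxide may compete, so that the wanted C15 benzoate forms in low yield. The regio-isomers are constitutional isomers and are removed, so the enantiomeric purity is not at stake. The fallback sets out from 5. The carbinol is silylated first (TBSCl, imidazole, DMF) to the epoxy silyl ether tert-butyl(dimethyl){(1R)-1-[(1S,6R)-4-methyl-7-oxabicyclo[4.1.0]hept-3-en-1-yl]ethoxy}silane F1. The epoxide is then opened by hydroxide under Lewis-acid-free SN2 conditions (KOH, DMSO–H2O, 100 °C), where only the secondary C15 can be attacked. This gives diol 8 directly, where the route is rejoined; steps 5 and 6 are then not needed.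

Step 7. The boat-like transannular capture of the mercurinium ion may be slower than its reversal or than capture by adventitious water, and the organomercurial may partly revert to the alkene on reduction. The fallback sets out from 8. Iodoetherification (N-iodosuccinimide, NaHCO3, MeCN, 0 °C) gives the isolable endo iodide (1S,2S,4S,5S)-1-[(1R)-1-{[tert-butyl(dimethyl)silyl]oxy}ethyl]-5-iodo-4-methyl-7-oxabicyclo[2.2.1]heptan-2-ol F2; its iodonium precursor forms reversibly and tolerates a slow ring closure. Radical deiodination (Bu3SnH, AIBN, toluene, 80 °C) then rejoins the route at 10.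

Step 12. Methyl may be transferred from aluminium in place of the alkenyl group, the ketal carbon C10 may ionise in competition with the acetal carbon C15, or exo selectivity may be incomplete. The fallback sets out from 14 and builds the alkene stepwise. The acetate is replaced by the small, linear prop-1-ynyl group (diethyl(prop-1-yn-1-yl)alane from prop-1-ynyllithium and Et2AlCl, CH2Cl2, −78 °C) to give tert-butyl(dimethyl){(1R)-1-[(1R,3S,5R)-5-methyl-3-(prop-1-yn-1-yl)-2,8-dioxabicyclo[3.2.1]octan-1-yl]ethoxy}silane F3. Hydrozirconation (Cp2Zr(H)Cl, THF, 50 °C, zirconium settling on the methyl-bearing carbon) and iodinolysis (I2) give tert-butyl{(1R)-1-[(1R,3S,5R)-3-[(1E)-2-iodoprop-1-en-1-yl]-5-methyl-2,8-dioxabicyclo[3.2.1]octan-1-yl]ethoxy}dimethylsilane F4. Negishi coupling with (4-methylpent-3-en-1-yl)zinc bromide (from 15 and zinc dust) under Pd(PPh3)4 (zerovalent palladium) proceeds with retention of the alkene geometry and rejoins the route at 19.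

**Further compounds**

F1 | step 4 | tert-butyl(dimethyl){(1R)-1-[(1S,6R)-4-methyl-7-oxabicyclo[4.1.0]hept-3-en-1-yl]ethoxy}silane | C[C@@H](O[Si](C)(C)C(C)(C)C)[C@]12CC=C(C)C[C@H]1O2
F2 | step 7 | (1S,2S,4S,5S)-1-[(1R)-1-{[tert-butyl(dimethyl)silyl]oxy}ethyl]-5-iodo-4-methyl-7-oxabicyclo[2.2.1]heptan-2-ol | C[C@@H](O[Si](C)(C)C(C)(C)C)[C@]12C[C@H](I)[C@](C)(C[C@@H]1O)O2
F3 | step 12 | tert-butyl(dimethyl){(1R)-1-[(1R,3S,5R)-5-methyl-3-(prop-1-yn-1-yl)-2,8-dioxabicyclo[3.2.1]octan-1-yl]ethoxy}silane | C[C@@H](O[Si](C)(C)C(C)(C)C)[C@]12CC[C@](C)(C[C@@H](C#CC)O1)O2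
F4 | step 12 | tert-butyl{(1R)-1-[(1R,3S,5R)-3-[(1E)-2-iodoprop-1-en-1-yl]-5-methyl-2,8-dioxabicyclo[3.2.1]octan-1-yl]ethoxy}dimethylsilane | C[C@@H](O[Si](C)(C)C(C)(C)C)[C@]12CC[C@](C)(C[C@@H](/C=C(\C)I)O1)O2
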